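**Plan**

1. Numbering (eremophilane): ring A = C1–C5 and C10, ring B = C5–C10, methyls on C4 and C5, isopropenyl on C7; β is the face of the C5 methyl.
2. Retrosynthesis: cut the two (Z)-hex-2-enoates (made last from alkynoates) to a 3,8,9-triol, then the C7–isopropenyl bond and the C9–O bond to a 3-keto-Δ9-en-8-one, then the C4–C5 bond by a retro-semipinacol to a hydrindenone.
3. Enabling feature: oxygenated C3 is flanked by C4 (H, Me) and quaternary C5, which is the product pattern of a 1,2-shift of C5 from a cyclopentanol carbon C3 to an exocyclic carbinol carbon C4.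
4. Forward: ring B and the cyclopentane C1–C2–C3–C5–C10 come from the (S)-Hajos–Parrish ketone; C4 and its methyl are added as an acyl anion equivalent; the shift of C5 expands the cyclopentane to ring A; ring B is then reduced, oxygenated at C9, alkenylated at C7 and reduced at C8; the esters come last.
5. Stereochemistry: C5 from the starting material; C4 by chelation-controlled reduction followed by stereospecific inversion in the shift; C10 and C3 by dissolving-metal reduction; C9 by α-face enol ether oxidation; C7 equatorial on protonation; C8 by equatorial hydride delivery; both Z-alkenes by syn semihydrogenation.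

Key step: step 5

Step 1
Reactants: 1 (S)-Hajos–Parrish ketone
Product: 2 (7aS)-5-ethoxy-7a-methyl-2,6,7,7a-tetrahydro-1H-inden-1-one (dienol ether of the enone)
Conditions: HC(OEt)3 (1.2 equiv), cat. PPTS, EtOH, rt; Et3N quench
Reagents that add atoms: triethyl orthoformate (CCOC(OCC)OCC)
Why: Acid-catalysed dienol ether formation (the steroid 3-enol ether protection) should occur only at the conjugated C8 carbonyl, because the C3 ketone next to quaternary C5 ketalises slowly; no stereocenter is formed.

Step 2
Reactants: 2 dienol ether; 3 ethyl vinyl ether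
Product: 5 (1S,7aS)-1-acetyl-1-hydroxy-7a-methyl-1,2,3,6,7,7a-hexahydro-5H-inden-5-one, via ethoxyvinyl carbinol 4 (not isolated)
Conditions: 3, t-BuLi, THF, −78 to 0 °C; CeCl3, −78 °C; then 2; then 1 M HCl, THF, rt
Reagents that add atoms: water (O)
Why: 1,2-Addition of an acyl anion equivalent (1-ethoxyvinyl organocerium, whose low basicity should suppress enolisation of the β,γ-unsaturated ketone) from the α-face opposite the angular methyl sets C3 with the hydroxyl β, and acid hydrolysis of both enol ethers releases the methyl ketone and the enone.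

Step 3
Reactants: 5 ketol enone
Product: 6 (1S,7aS)-1-hydroxy-1-[(1R)-1-hydroxyethyl]-7a-methyl-1,2,3,6,7,7a-hexahydro-5H-inden-5-one
Conditions: Zn(BH4)2, Et2O, −20 °C
Reagents that add atoms: none
Why: Chelation-controlled reduction (Cram-chelate model): zinc bridges the tertiary hydroxyl and the C4 carbonyl and hydride enters from the C2 methylene side, away from quaternary C5 and its C6 substituent, which should give the 4R carbinol, while the conjugated enone is reduced much more slowly by this reagent.

Step 4
Reactants: 6 diol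
Product: 7 (1R)-1-[(1S,7aS)-1-hydroxy-7a-methyl-5-oxo-2,3,5,6,7,7a-hexahydro-1H-inden-1-yl]ethyl methanesulfonate
Conditions: MsCl, Et3N, CH2Cl2, −20 °C
Reagents that add atoms: methanesulfonyl chloride (CS(=O)(=O)Cl)
Why: Sulfonylation of the secondary hydroxyl leaves the C4–O bond intact, so C4 keeps its configuration, and the tertiary C3 hydroxyl does not react.

Step 5
Reactants: 7 hydroxy mesylate
Product: 8 (4aR,5R)-4a,5-dimethyl-4,4a,7,8-tetrahydronaphthalene-2,6(3H,5H)-dione (4β,5β-dimethyl-Δ9-ene-3,8-dione in eremophilane numbering)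
Conditions: Et2AlCl (2 equiv), CH2Cl2, −78 to −20 °C
Reagents that add atoms: none
Why: Et2AlCl turns the tertiary C3 hydroxyl into an aluminium alkoxide and activates the mesylate, and as the C4–O bond ionises the antiperiplanar C3–C5 bond shifts to C4 while the alkoxide becomes the C3 ketone. The closest known reaction type is the organoaluminium-promoted semipinacol rearrangement of β-mesyloxy tertiary alcohols, as in the D-homoannulation of 17-hydroxy-20-sulfonyloxy steroids. No ring is closed end to end: the cyclopentane C1–C2–C3–C5–C10 takes up C4 between C3 and C5, so ring A arises by a one-carbon ring expansion. The only new stereocenter, C4, is set by stereospecific inversion at the mesylate carbon, so the 4R carbinol becomes the 4β-methyl group cis to the methyl on C5, which migrates with retention. The step needs C5 to migrate in preference to C2 and to epoxide closure: C5 is the more substituted and therefore better migrating terminus, the rotamer with the mesylate anti to C3–C5 keeps the C4 methyl outside the ring whereas the rotamer for C2 migration forces it under the ring, and the O–Al bond disfavours SN2 closure to the epoxide.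

Step 6
Reactants: 8 enedione
Product: 10 3α,8-bis(triethylsilyloxy)-4β,5β-dimethyl-10αH-decal-8-ene, via dilithium alkoxide enolate 9 (not isolated)
Conditions: Li (5 equiv), t-BuOH (2 equiv), NH3/THF, −78 to −33 °C; isoprene; NH3 evaporated; TESCl, Et3N, THF, 0 °C
Reagents that add atoms: chlorotriethylsilane (CC[Si](Cl)(CC)CC)
Why: Dissolving-metal reduction should convert the enone into the trans-decalin C8 enolate by axial protonation at C10 anti to the angular methyl, and the C3 ketone into the thermodynamically favoured equatorial 3α-alkoxide (hydride reagents would give the axial alcohol here because of the syn-axial C5 methyl); silylation of both O–Li bonds fixes the Δ8 enol ether regiochemistry.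

Step 7
Reactants: 10 bis-silyl enol ether
Product: 12 3α,9α-bis(triethylsilyloxy)-4β,5β-dimethyl-10αH-decalin-8-one, via silyloxy epoxide 11 (not isolated)
Conditions: mCPBA (1.05 equiv), NaHCO3, CH2Cl2, −20 °C to rt
Reagents that add atoms: mCPBA (OOC(=O)c1cccc(Cl)c1)
Why: Rubottom oxidation: the peracid should epoxidise the silyl enol ether from the α-face, the β-face at C9 being screened by the syn-axial C5 methyl, and 1,4-silyl migration opens the epoxide to the 9α (equatorial, also thermodynamically preferred) silyloxy ketone.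

Step 8
Reactants: 12 silyloxy ketone; 13 2-bromopropene
Product: 14 7α-isopropenyl-3α,9α-bis(triethylsilyloxy)-4β,5β-dimethyl-10αH-decalin-8-one
Conditions: LiHMDS (2.2 equiv), Pd(dba)2 (cat.), Q-Phos (cat.), toluene, rt; AcOH quench at −78 °C
Reagents that add atoms: none
Why: Palladium-catalysed α-alkenylation of a ketone enolate with an alkenyl bromide: the kinetic enolate should form at the C7 methylene (C9 is a tertiary, silyloxy-bearing position), and C7 is fixed on protonation of the product enolate, axial proton delivery placing the isopropenyl group equatorial (α) because the epimer would be syn-axial to the C5 methyl.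

Step 9
Reactants: 14 isopropenyl ketone
Product: 16 7α-isopropenyl-4β,5β-dimethyl-10αH-decalin-3α,8α,9α-triol, via bis-silyl 8α-alcohol 15 (not isolated)
Conditions: L-Selectride, THF, −78 °C; then 1 M HCl, THF/H2O, 0 °C to rt
Reagents that add atoms: none
Why: The bulky trialkylborohydride should attack the C8 carbonyl along the equatorial trajectory to give the axial 8α-alcohol cis to both flanking equatorial substituents, and the acid work-up hydrolyses both triethylsilyl ethers.

Step 10
Reactants: 16 triol; 17 hex-2-ynoic acid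
Product: 18 8α-hydroxy-7α-isopropenyl-4β,5β-dimethyl-10αH-decalin-3α,9α-diyl bis(hex-2-ynoate)
Conditions: 17 (2.3 equiv), DCC, DMAP (cat.), CH2Cl2, −20 to 0 °C
Reagents that add atoms: none
Why: Steglich esterification should acylate the two equatorial hydroxyls at C3 and C9 while the axial C8 hydroxyl, flanked by two equatorial substituents, reacts far more slowly; the alkynoic acid is used because it has no alkene geometry to lose under basic acylation conditions.

Step 11
Reactants: 18 bis-alkynoate
Product: 19 8α-hydroxy-7α-isopropenyl-4β,5β-dimethyl-10αH-decalin-3α,9α-diyl bis[(2Z)-hex-2-enoate] (target)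
Conditions: H2 (1 atm), Lindlar catalyst, quinoline, EtOAc, rt
Reagents that add atoms: none
Why: Lindlar semihydrogenation adds one equivalent of hydrogen syn to each conjugated alkyne to give both (Z)-enoates, and the poisoned catalyst should leave the 1,1-disubstituted isopropenyl alkene untouched.

**Compound list**

1 | (S)-Hajos–Parrish ketone, (7aS)-7a-methyl-2,3,7,7a-tetrahydro-1H-indene-1,5(6H)-dione | C[C@]12CCC(=O)C=C1CCC2=O | starting material
2 | (7aS)-5-ethoxy-7a-methyl-2,6,7,7a-tetrahydro-1H-inden-1-one (double bonds C3=C3a and C4=C5) | C1C[C@]2(C)C(=O)CC=C2C=C1OCC | intermediate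
3 | ethyl vinyl ether | C=COCC | starting material
4 | (1S,7aS)-5-ethoxy-1-(1-ethoxyethenyl)-7a-methyl-2,6,7,7a-tetrahydro-1H-inden-1-ol (OH cis to the 7a-methyl) | C1C[C@]2(C)[C@](O)(C(=C)OCC)CC=C2C=C1OCC | intermediate (not isolated)
5 | (1S,7aS)-1-acetyl-1-hydroxy-7a-methyl-1,2,3,6,7,7a-hexahydro-5H-inden-5-one (OH cis to the 7a-methyl) | C1C[C@]2(C)[C@](O)(C(C)=O)CCC2=CC1=O | intermediate
6 | (1S,7aS)-1-hydroxy-1-[(1R)-1-hydroxyethyl]-7a-methyl-1,2,3,6,7,7a-hexahydro-5H-inden-5-one | C1C[C@]2(C)[C@](O)([C@@H](C)O)CCC2=CC1=O | intermediate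
7 | (1R)-1-[(1S,7aS)-1-hydroxy-7a-methyl-5-oxo-2,3,5,6,7,7a-hexahydro-1H-inden-1-yl]ethyl methanesulfonate | C1C[C@]2(C)[C@](O)([C@@H](C)OS(C)(=O)=O)CCC2=CC1=O | intermediate
8 | (4aR,5R)-4a,5-dimethyl-4,4a,7,8-tetrahydronaphthalene-2,6(3H,5H)-dione | C1C[C@]2(C)[C@@H](C)C(=O)CCC2=CC1=O | intermediate
9 | dilithium salt of the 3α-alkoxide and Δ8 C8-enolate of 4β,5β-dimethyl-10αH-decalin | C1C[C@]2(C)[C@@H](C)[C@H]([O-])CC[C@H]2C=C1[O-].[Li+].[Li+] | intermediate (not isolated)
10 | 3α,8-bis(triethylsilyloxy)-4β,5β-dimethyl-10αH-decal-8-ene | C1C[C@]2(C)[C@@H](C)[C@H](O[Si](CC)(CC)CC)CC[C@H]2C=C1O[Si](CC)(CC)CC | intermediate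
11 | 8α,9α-epoxy-3α,8β-bis(triethylsilyloxy)-4β,5β-dimethyl-10αH-decalin | C1C[C@]2(C)[C@@H](C)[C@H](O[Si](CC)(CC)CC)CC[C@H]2[C@@H]3O[C@]13O[Si](CC)(CC)CC | intermediate (not isolated)
12 | 3α,9α-bis(triethylsilyloxy)-4β,5β-dimethyl-10αH-decalin-8-one | C1C[C@]2(C)[C@@H](C)[C@H](O[Si](CC)(CC)CC)CC[C@H]2[C@H](O[Si](CC)(CC)CC)C1=O | intermediate
13 | 2-bromopropene | CC(Br)=C | starting material
14 | 7α-isopropenyl-3α,9α-bis(triethylsilyloxy)-4β,5β-dimethyl-10αH-decalin-8-one | C=C(C)[C@@H]1C[C@]2(C)[C@@H](C)[C@H](O[Si](CC)(CC)CC)CC[C@H]2[C@H](O[Si](CC)(CC)CC)C1=O | intermediate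
15 | 7α-isopropenyl-3α,9α-bis(triethylsilyloxy)-4β,5β-dimethyl-10αH-decalin-8α-ol | C=C(C)[C@@H]1C[C@]2(C)[C@@H](C)[C@H](O[Si](CC)(CC)CC)CC[C@H]2[C@H](O[Si](CC)(CC)CC)[C@@H]1O | intermediate (not isolated)
16 | 7α-isopropenyl-4β,5β-dimethyl-10αH-decalin-3α,8α,9α-triol | C=C(C)[C@@H]1C[C@]2(C)[C@@H](C)[C@H](O)CC[C@H]2[C@H](O)[C@@H]1O | intermediate
17 | hex-2-ynoic acid | CCCC#CC(=O)O | starting material
18 | 8α-hydroxy-7α-isopropenyl-4β,5β-dimethyl-10αH-decalin-3α,9α-diyl bis(hex-2-ynoate) | C=C(C)[C@@H]1C[C@]2(C)[C@@H](C)[C@H](OC(=O)C#CCCC)CC[C@H]2[C@H](OC(=O)C#CCCC)[C@@H]1O | intermediate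
19 | 8α-hydroxy-7α-isopropenyl-4β,5β-dimethyl-10αH-decalin-3α,9α-diyl bis[(2Z)-hex-2-enoate] (CNP0420276.1) | C=C(C)[C@@H]1C[C@]2(C)[C@@H](C)[C@H](OC(=O)/C=C\CCC)CC[C@H]2[C@H](OC(=O)/C=C\CCC)[C@@H]1O | target

Total step count: 11. Longest linear sequence: 11 steps (1 to 19); compounds 3, 13 and 17 are purchased.

**Steps most likely to fail**

Step 8. The coupling may stall at the hindered enolate, alkenylate C7 twice, move the new alkene into conjugation with the ketone, or protonate C7 from the wrong face. The fallback sets out from 12 and builds the isopropenyl group by aldol addition and dehydration. LDA (THF, −78 °C) followed by acetone should give the 7α-(2-hydroxypropan-2-yl) ketone F1, the electrophile entering from the α-face away from the C5 methyl. L-Selectride then gives the 8α,11-diol F2. Burgess reagent (benzene, rt) should dehydrate the tertiary alcohol towards a methyl group, the flanked axial secondary hydroxyl reacting much more slowly. This gives 15, which is hydrolysed to 16 as in step 9.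

Step 6. The C3 ketone may escape reduction through enolisation, the C8 enolate may be over-reduced, or silylation may be incomplete. The fallback sets out from 8 and separates the two reductions. NaBH4 (MeOH/CH2Cl2, −40 °C) reduces only the saturated ketone and, by equatorial attack past the syn-axial C5 methyl, should give the axial 3β-alcohol F3. Mitsunobu inversion (4-nitrobenzoic acid, PPh3, DIAD, THF) gives the 3α-(4-nitrobenzoate) F4, and methanolysis (K2CO3, MeOH) the 3α-alcohol F5. Li/NH3 reduction of the enone alone (the hydroxyl serves as proton source) followed by TESCl and Et3N returns to the route at 10 by way of 9.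

Step 3. Hydride delivery may show poor or reversed facial selectivity, and the 4S carbinol would steer the shift of step 5 towards migration of C2 or epoxide closure. The fallback sets out from 2 and needs no carbinol stereocenter. 1,1-Dibromoethyllithium (1,1-dibromoethane, LDA, THF, −100 °C) adds to the C3 ketone from the α-face to give the dibromo carbinol F6. n-BuLi (2 equiv, −78 °C to rt) generates the β-oxido carbenoid, in which the more substituted C5 should migrate to give the ring-expanded C3(4)-enolate. Protonation with AcOH at −78 °C from the α-face, anti to the adjacent C5 methyl, sets the 4β-methyl group, and aqueous acid work-up hydrolyses the dienol ether and returns to the route at 8.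

**Further compounds**

F1 | step 8 | 7α-(2-hydroxypropan-2-yl)-3α,9α-bis(triethylsilyloxy)-4β,5β-dimethyl-10αH-decalin-8-one | CC(C)(O)[C@@H]1C[C@]2(C)[C@@H](C)[C@H](O[Si](CC)(CC)CC)CC[C@H]2[C@H](O[Si](CC)(CC)CC)C1=O
F2 | step 8 | 7α-(2-hydroxypropan-2-yl)-3α,9α-bis(triethylsilyloxy)-4β,5β-dimethyl-10αH-decalin-8α-ol | CC(C)(O)[C@@H]1C[C@]2(C)[C@@H](C)[C@H](O[Si](CC)(CC)CC)CC[C@H]2[C@H](O[Si](CC)(CC)CC)[C@@H]1O
F3 | step 6 | 3β-hydroxy-4β,5β-dimethyl-decal-9-en-8-one (axial alcohol) | C1C[C@]2(C)[C@@H](C)[C@@H](O)CCC2=CC1=O
F4 | step 6 | 4β,5β-dimethyl-8-oxo-decal-9-en-3α-yl 4-nitrobenzoate | C1C[C@]2(C)[C@@H](C)[C@H](OC(=O)c3ccc(cc3)[N+](=O)[O-])CCC2=CC1=O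
F5 | step 6 | 3α-hydroxy-4β,5β-dimethyl-decal-9-en-8-one (equatorial alcohol) | C1C[C@]2(C)[C@@H](C)[C@H](O)CCC2=CC1=O
F6 | step 3 | (1S,7aS)-1-(1,1-dibromoethyl)-5-ethoxy-7a-methyl-2,6,7,7a-tetrahydro-1H-inden-1-ol | C1C[C@]2(C)[C@](O)(C(C)(Br)Br)CC=C2C=C1OCC
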